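The dione ring (C19, C21, C23, C25, C26, C27) is made one carbon short. A cis-fused β-keto-lactone cyclopentanone (C19–C21–C25–C26–C27), closed by Dieckmann condensation inside the finished 11-membered ring, is enlarged by Lewis-acid TMS-diazomethane homologation. Because C19 is quaternary and carries the lactone carbonyl C17, only C25 migrates. The inserted C23 is then the sole enolisable α-carbon of C21=O and is oxidised to the dione. Upstream, an exo-selective Diels–Alder reaction of a lactate-derived methylene-dioxolanone sets C6, C12 and C15, a tetronate triflate is joined to a desymmetrised syn-dimethyl zinc reagent, and ring-closing metathesis closes the macrocycle.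

Key step: step 22

Remark (locants): atoms are labelled in the order of the target SMILES, hydrogens omitted: C1 (methyl on C2), C2–C6, C7=C8, C9 (carboxyl), C12 (methyl C13), C14, C15 (spiro), O16, C17 (lactone C=O), C19 (methyl C20), C21, C23, C25, C26, C27, C28 (methyl C29), C30.

Remark (assumption): C25 is α to the C23 ketone in the target and therefore epimerisable. The drawn configuration (C28 and C15 cis on the six-membered ring) is taken as the only low-strain arrangement of the C25/C27-bridged framework. C25 is carried as an epimer mixture in 20–27 and left unassigned there, as are the C3=C4 geometry of 24 and the silyl-bearing C23 of 30.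

Step 1
Reactants: 1 (S)-lactic acid; 2 pivalaldehyde
Product: 3 (2S,5S)-2-tert-butyl-5-methyl-1,3-dioxolan-4-one
Conditions: p-TsOH (cat.), H2SO4 (cat.), pentane, reflux, water separator; crystallisation of the cis isomer
Reagents that add atoms: none
Why: Acid-catalysed acetalisation of the α-hydroxy acid, in which the lactate centre should control the new acetal centre (cis acetal favoured and purified by crystallisation).

Step 2
Reactants: 3 (2S,5S)-2-tert-butyl-5-methyl-1,3-dioxolan-4-one
Product: 4 (2R,5R)-5-bromo-2-tert-butyl-5-methyl-1,3-dioxolan-4-one (Br trans to tert-butyl)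
Conditions: NBS, AIBN (cat.), CCl4, reflux
Reagents that add atoms: N-bromosuccinimide, BrN1C(=O)CCC1=O
Why: Wohl–Ziegler-type radical bromination at the captodative C5–H, with bromine delivered anti to the tert-butyl group (this centre is removed in step 3).

Step 3
Reactants: 4 (2R,5R)-5-bromo-2-tert-butyl-5-methyl-1,3-dioxolan-4-one
Product: 5 (S)-2-tert-butyl-5-methylene-1,3-dioxolan-4-one
Conditions: DBU, benzene, 0 → 25 °C
Reagents that add atoms: none
Why: E2 dehydrobromination should give the exocyclic captodative alkene while the acetal centre stays untouched.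

Step 4
Reactants: 6 pent-1-en-4-yne
Product: 8 (E)-octa-4,7-dien-3-one, via alkenylzirconocene chloride 7 (not isolated)
Conditions: Cp2Zr(H)Cl, CH2Cl2, 25 °C; then EtCOCl, CuBr·SMe2 (10 mol %), 25 °C
Reagents that add atoms: propionyl chloride, CCC(=O)Cl
Why: syn-Hydrozirconation of the terminal alkyne (faster than of the alkene) gives the (E)-alkenylzirconium species, whose copper-catalysed acylation retains the E geometry.

Step 5
Reactants: 8 (E)-octa-4,7-dien-3-one
Product: 9 (4E,6Z)-6-(tert-butyldimethylsilyloxy)octa-1,4,6-triene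
Conditions: TBSOTf, Et3N, Et2O, −78 → 0 °C
Reagents that add atoms: tert-butyldimethylsilyl triflate, CC(C)(C)[Si](C)(C)OS(=O)(=O)C(F)(F)F
Why: Soft enolisation at the α′-CH2 should give the favoured (Z)-enol silane (methyl anti to the dienyl chain), that is, a 2-silyloxydiene with both terminal substituents "outside".

Step 6
Reactants: 5 (S)-2-tert-butyl-5-methylene-1,3-dioxolan-4-one; 9 (4E,6Z)-6-(tert-butyldimethylsilyloxy)octa-1,4,6-triene
Product: 10 spiro-dioxolanone Diels–Alder adduct (cyclohexene with C6 allyl, C7=C8–OTBS, C12 methyl, C15 spiro; O16 cis to allyl and methyl)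
Conditions: toluene, BHT (cat.), 70 °C, sealed tube
Reagents that add atoms: none
Why: Diels–Alder reaction in which the 2-silyloxy group directs C12 to the methylene carbon and C6 to the quaternary carbon; the exo (C=O exo) transition state typical of this dienophile, on the face anti to tert-butyl, should set C6, C12 and C15 together.

Step 7
Reactants: 10 spiro-dioxolanone Diels–Alder adduct
Product: 12 spiro-tetronic acid (4-hydroxybutenolide C15–O16–C17(=O)–C19H=C27–OH), via β-keto ester 11 (not isolated)
Conditions: MeOAc, LDA, THF, −78 °C; then 10, −78 → 25 °C; aq. NH4Cl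
Reagents that add atoms: lithium enolate of methyl acetate, [Li]OC(=C)OC
Why: Claisen acylation of the ester enolate by the acylal carbonyl C27 expels pivalaldehyde and the C15 alkoxide, which lactonises onto the β-keto ester (tetronic acid synthesis from dioxolanones); no stereocentre is touched.

Step 8
Reactants: 12 spiro-tetronic acid
Product: 13 spiro-tetronate triflate (C27–OTf)
Conditions: PhNTf2, i-Pr2NEt, CH2Cl2, 0 → 25 °C
Reagents that add atoms: N-phenyl-bis(trifluoromethanesulfonimide), O=S(=O)(N(c1ccccc1)S(=O)(=O)C(F)(F)F)C(F)(F)F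
Why: O-Sulfonylation of the acidic vinylogous acid with a mild triflyl donor avoids acid that would cleave the enol silane.

Step 9
Reactants: 14 cis-3,5-dimethylcyclohexanone (meso)
Product: 15 (3S,5R)-3,5-dimethyl-1-(trimethylsilyloxy)cyclohexene
Conditions: lithium (S,S)-bis(1-phenylethyl)amide, LiCl, TMSCl (in situ), THF, −100 °C
Reagents that add atoms: chlorotrimethylsilane, C[Si](C)(C)Cl
Why: Enantioselective deprotonation of the meso ketone by the C2-symmetric chiral lithium amide with in situ silylation differentiates the enantiotopic α-CH2 groups and so fixes both methyl centres (later C2 and C28); the (S,S)-base is assigned by analogy with 4-substituted cyclohexanones, and its antipode would be used if the sense proved opposite.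

Step 10
Reactants: 15 (3S,5R)-3,5-dimethyl-1-(trimethylsilyloxy)cyclohexene
Product: 16 (3R,5S)-3,5-dimethyl-6-oxohexanoic acid
Conditions: O3, CH2Cl2, −78 °C; Me2S, −78 → 25 °C; aqueous work-up
Reagents that add atoms: ozone, [O-][O+]=O
Why: Ozonolysis of the enol silane cleaves C1=C2 regiospecifically to the silyl ester and aldehyde, and work-up hydrolyses the silyl ester without touching the stereocentres.

Step 11
Reactants: 16 (3R,5S)-3,5-dimethyl-6-oxohexanoic acid
Product: 17 methyl (3R,5S)-3,5-dimethyl-6-oxohexanoate
Conditions: TMSCHN2, MeOH/toluene, 0 °C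
Reagents that add atoms: trimethylsilyldiazomethane, C[Si](C)(C)C=[N+]=[N-]
Why: Neutral esterification by diazomethane released in situ, so the α-methyl aldehyde should not epimerise.

Step 12
Reactants: 17 methyl (3R,5S)-3,5-dimethyl-6-oxohexanoate
Product: 18 methyl (3R,5S)-3,5-dimethylhept-6-enoate
Conditions: Ph3PCH3Br, KHMDS, THF, 0 °C; then 17, −78 → 0 °C
Reagents that add atoms: methylenetriphenylphosphorane, C=P(c1ccccc1)(c1ccccc1)c1ccccc1
Why: Wittig methylenation at low temperature should convert the aldehyde to the vinyl group faster than it enolises.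

Step 13
Reactants: 18 methyl (3R,5S)-3,5-dimethylhept-6-enoate
Product: 20 methyl (3R,5S)-2-(hydroxymethyl)-3,5-dimethylhept-6-enoate (C2 epimers), via lithium enolate 19 (not isolated)
Conditions: LDA, THF, −78 °C; CH2O (gas, from paraformaldehyde), −78 → −20 °C; aq. NH4Cl
Reagents that add atoms: formaldehyde, C=O
Why: Aldol addition of the ester enolate to monomeric formaldehyde installs C26; the new centre (C25) forms without control, which is irrelevant (see remark).

Step 14
Reactants: 20 methyl (3R,5S)-2-(hydroxymethyl)-3,5-dimethylhept-6-enoate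
Product: 21 methyl (3R,5S)-2-(iodomethyl)-3,5-dimethylhept-6-enoate (C2 epimers)
Conditions: I2, PPh3, imidazole, CH2Cl2, 0 → 25 °C
Reagents that add atoms: iodine, II
Why: Appel-type iodination of the primary alcohol under buffered conditions should avoid elimination to the acrylate.

Step 15
Reactants: 21 methyl (3R,5S)-2-(iodomethyl)-3,5-dimethylhept-6-enoate; 13 spiro-tetronate triflate
Product: 23 4-alkylbutenolide diene (C27–C26H2–C25H(CO2Me)–C28…C3H=CH2; allyl on C6), via organozinc iodide 22 (not isolated)
Conditions: Zn dust (activated with TMSCl and 1,2-dibromoethane), DMF, 25 °C; then 13, Pd(PPh3)4 (5 mol %), LiCl, 25 → 40 °C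
Reagents that add atoms: none
Why: Zinc insertion gives a β-zincio ester that tolerates its own ester group, and Negishi coupling with the electron-poor vinyl triflate should form C26–C27 without touching the enol silane or the alkenes.

Step 16
Reactants: 23 4-alkylbutenolide diene
Product: 24 macrocyclic butenolide (11-membered ring with C3=C4)
Conditions: 2nd-generation Ru–NHC benzylidene metathesis catalyst (10 mol %), 1,4-benzoquinone (10 mol %), CH2Cl2 (1 mM), 40 °C
Reagents that add atoms: none
Why: Ring-closing metathesis of the two monosubstituted alkenes closes the 11-membered carbocycle, a ring size that has precedent for this reaction on spirotetronate frameworks; the planar C27 lets the chain reach the allyl group, and alkene geometry is irrelevant.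

Step 17
Reactants: 24 macrocyclic butenolide
Product: 25 saturated macrocyclic γ-lactone (C27–H set; C19H2)
Conditions: H2 (3 atm), 5 % Rh/Al2O3, EtOAc, 25 °C
Reagents that add atoms: none
Why: Heterogeneous hydrogenation saturates C3=C4 and the β,β-disubstituted butenolide from the face not covered by the macrocycle, which sets C27–H anti to C6; the hindered trisubstituted enol silane is expected to survive, and rhodium is chosen to limit double-bond migration past C2.

Step 18
Reactants: 25 saturated macrocyclic γ-lactone
Product: 26 enol triflate (C7=C8–OTf)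
Conditions: CsF, PhNTf2, DME, 25 °C
Reagents that add atoms: N-phenyl-bis(trifluoromethanesulfonimide), O=S(=O)(N(c1ccccc1)S(=O)(=O)C(F)(F)F)C(F)(F)F
Why: Fluoride cleaves the enol silane to the regiodefined enolate, which is trapped at oxygen, so C12 is never exposed to an equilibrating ketone.

Step 19
Reactants: 26 enol triflate
Product: 27 2-(trimethylsilyl)ethyl enoate (C8–CO2CH2CH2SiMe3)
Conditions: CO (1 atm), Pd(OAc)2 (10 mol %), dppf (12 mol %), Et3N, Me3SiCH2CH2OH, DMF, 60 °C
Reagents that add atoms: carbon monoxide, [C-]#[O+]; 2-(trimethylsilyl)ethanol, C[Si](C)(C)CCO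
Why: Palladium-catalysed alkoxycarbonylation of the vinyl triflate gives the enoate as a fluoride-labile ester, chosen because the end product would not tolerate hydroxide.

Step 20
Reactants: 27 2-(trimethylsilyl)ethyl enoate
Product: 28 cis-fused β-keto-lactone cyclopentanone (ring C19–C21–C25–C26–C27; C19–H)
Conditions: LiHMDS (2.5 equiv), THF, −78 → 25 °C; aq. NH4Cl
Reagents that add atoms: none
Why: Dieckmann condensation in which the more acidic lactone α-CH2 (C19) attacks the C25 ester (5-exo-trig) and the product is drained off as its stabilised β-dicarbonyl enolate; cis ring fusion is forced, and only the C25 epimer with C28 cis to C15 can cyclise while the other equilibrates by enolisation.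

Step 21
Reactants: 28 cis-fused β-keto-lactone cyclopentanone
Product: 29 C19-methylated β-keto-lactone cyclopentanone
Conditions: K2CO3, MeI, acetone, 25 °C
Reagents that add atoms: iodomethane, CI
Why: C-Alkylation of the β-keto-lactone enolate places the methyl on the convex face because only the cis-fused bicyclo[3.3.0] system can form, which sets the quaternary C19.

Step 22
Reactants: 29 C19-methylated β-keto-lactone cyclopentanone
Product: 31 ring-enlarged cyclohexanone (C21=O, C23H2), via α-silyl ketone 30 (not isolated)
Conditions: TMSCHN2 (2 equiv), BF3·OEt2 (1.5 equiv), CH2Cl2, −78 → −20 °C; then 1 M HCl, THF, 25 °C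
Reagents that add atoms: trimethylsilyldiazomethane, C[Si](C)(C)C=[N+]=[N-]
Why: BF3 activates the only ketone (C21), the diazo carbon adds from the convex face (the side of the C19 methyl, away from the lactone and the macrocyclic bridge), and the β-oxido diazonium ion loses N2 with 1,2-shift of the C21–C25 bond, which places the new carbon C23 between C21 and C25 (Tiffeneau–Demjanov-type diazoalkane homologation). The closest known reactions are Lewis-acid TMSCHN2 ring enlargements of 2,2-disubstituted cycloalkanones and 2-alkyl-2-alkoxycarbonylcyclopentanones, in which the less substituted, non-acylated α-carbon migrates. No ring is closed: the five-membered ring C19–C21–C25–C26–C27 becomes the six-membered ring by insertion, while the lactone and the 11-membered ring stay intact. No lasting stereocentre is created (the silyl-bearing C23 of 30 is protodesilylated to CH2), and C25 migrates with retention, so C19, C25 and C27 are carried over unchanged. The selectivity needed is migration of C25 and not C19, which is secured because C19 is quaternary and bears the electron-withdrawing lactone carbonyl C17; the bulky silyl group of 30 should also suppress a second homologation and disfavour epoxide formation.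

Step 23
Reactants: 31 ring-enlarged cyclohexanone
Product: 32 1,2-dione 2-(trimethylsilyl)ethyl ester
Conditions: SeO2, 1,4-dioxane/H2O (20:1), 90 °C
Reagents that add atoms: selenium dioxide, O=[Se]=O
Why: Riley oxidation (as for camphor to camphorquinone) acts on C23, the only enolisable position of C21=O because C19 is quaternary; C25, now α to a ketone, can settle in its cis-bridged arrangement.

Step 24
Reactants: 32 1,2-dione 2-(trimethylsilyl)ethyl ester
Product: 33 CNP0115928.1
Conditions: TBAF, AcOH (1:1), THF, 0 → 25 °C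
Reagents that add atoms: none
Why: Fluoride-induced β-elimination of the 2-(trimethylsilyl)ethyl ester under acetic acid buffering releases the acid without the base that could trigger retro-Claisen cleavage or benzilic acid rearrangement.

Compound list
1 | (S)-lactic acid | C[C@H](O)C(=O)O | starting material
2 | pivalaldehyde | CC(C)(C)C=O | starting material
3 | (2S,5S)-2-tert-butyl-5-methyl-1,3-dioxolan-4-one | C[C@@H]1O[C@H](C(C)(C)C)OC1=O | intermediate
4 | (2R,5R)-5-bromo-2-tert-butyl-5-methyl-1,3-dioxolan-4-one | C[C@]1(Br)O[C@H](C(C)(C)C)OC1=O | intermediate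
5 | (S)-2-tert-butyl-5-methylene-1,3-dioxolan-4-one | C=C1O[C@H](C(C)(C)C)OC1=O | intermediate
6 | pent-1-en-4-yne | C#CCC=C | starting material
7 | (E)-penta-1,4-dienylzirconocene chloride | C=CC/C=C/[Zr](Cl)(C1C=CC=C1)C1C=CC=C1 | intermediate (not isolated)
8 | (E)-octa-4,7-dien-3-one | CCC(=O)/C=C/CC=C | intermediate
9 | (4E,6Z)-6-(tert-butyldimethylsilyloxy)octa-1,4,6-triene | C/C=C(O[Si](C)(C)C(C)(C)C)/C=C/CC=C | intermediate
10 | spiro-dioxolanone Diels–Alder adduct (C6 allyl, C7=C8–OTBS, C12 methyl, C15 spiro, acetal S) | C=CC[C@H]1C=C(O[Si](C)(C)C(C)(C)C)[C@@H](C)C[C@@]12O[C@H](C(C)(C)C)OC2=O | intermediate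
11 | γ-hydroxy β-keto methyl ester (C15–OH, C27=O, C19H2, C17 ester) | C=CC[C@H]1C=C(O[Si](C)(C)C(C)(C)C)[C@@H](C)C[C@]1(O)C(=O)CC(=O)OC | intermediate (not isolated)
12 | spiro-tetronic acid | C=CC[C@H]1C=C(O[Si](C)(C)C(C)(C)C)[C@@H](C)C[C@@]12OC(=O)C=C2O | intermediate
13 | spiro-tetronate triflate | C=CC[C@H]1C=C(O[Si](C)(C)C(C)(C)C)[C@@H](C)C[C@@]12OC(=O)C=C2OS(=O)(=O)C(F)(F)F | intermediate
14 | cis-3,5-dimethylcyclohexanone (meso) | O=C1C[C@H](C)C[C@H](C)C1 | starting material
15 | (3S,5R)-3,5-dimethyl-1-(trimethylsilyloxy)cyclohexene | C[Si](C)(C)OC1=C[C@@H](C)C[C@@H](C)C1 | intermediate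
16 | (3R,5S)-3,5-dimethyl-6-oxohexanoic acid | OC(=O)C[C@H](C)C[C@H](C)C=O | intermediate
17 | methyl (3R,5S)-3,5-dimethyl-6-oxohexanoate | COC(=O)C[C@H](C)C[C@H](C)C=O | intermediate
18 | methyl (3R,5S)-3,5-dimethylhept-6-enoate | COC(=O)C[C@H](C)C[C@H](C)C=C | intermediate
19 | lithium enolate of 18 | COC(O[Li])=C[C@H](C)C[C@H](C)C=C | intermediate (not isolated)
20 | methyl (3R,5S)-2-(hydroxymethyl)-3,5-dimethylhept-6-enoate (C2 epimers) | COC(=O)C(CO)[C@H](C)C[C@H](C)C=C | intermediate
21 | methyl (3R,5S)-2-(iodomethyl)-3,5-dimethylhept-6-enoate (C2 epimers) | COC(=O)C(CI)[C@H](C)C[C@H](C)C=C | intermediate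
22 | organozinc iodide from 21 | COC(=O)C(C[Zn]I)[C@H](C)C[C@H](C)C=C | intermediate (not isolated)
23 | 4-alkylbutenolide diene (C25 epimers) | C=CC[C@H]1C=C(O[Si](C)(C)C(C)(C)C)[C@@H](C)C[C@@]12OC(=O)C=C2CC(C(=O)OC)[C@H](C)C[C@H](C)C=C | intermediate
24 | macrocyclic butenolide (C3=C4 E/Z, C25 epimers) | C[C@@H]1C=CC[C@H]2C=C(O[Si](C)(C)C(C)(C)C)[C@@H](C)C[C@@]23OC(=O)C=C3CC(C(=O)OC)[C@H](C)C1 | intermediate
25 | saturated macrocyclic γ-lactone (C25 epimers) | C[C@@H]1CCC[C@H]2C=C(O[Si](C)(C)C(C)(C)C)[C@@H](C)C[C@@]23OC(=O)C[C@H]3CC(C(=O)OC)[C@H](C)C1 | intermediate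
26 | enol triflate (C25 epimers) | C[C@@H]1CCC[C@H]2C=C(OS(=O)(=O)C(F)(F)F)[C@@H](C)C[C@@]23OC(=O)C[C@H]3CC(C(=O)OC)[C@H](C)C1 | intermediate
27 | 2-(trimethylsilyl)ethyl enoate (C25 epimers) | C[C@@H]1CCC[C@H]2C=C(C(=O)OCC[Si](C)(C)C)[C@@H](C)C[C@@]23OC(=O)C[C@H]3CC(C(=O)OC)[C@H](C)C1 | intermediate
28 | cis-fused β-keto-lactone cyclopentanone (C19–H) | C[C@@H]1CCC[C@H]2C=C(C(=O)OCC[Si](C)(C)C)[C@@H](C)C[C@@]23OC(=O)[C@H]2C(=O)[C@H](C[C@H]23)[C@H](C)C1 | intermediate
29 | C19-methylated β-keto-lactone cyclopentanone | C[C@@H]1CCC[C@H]2C=C(C(=O)OCC[Si](C)(C)C)[C@@H](C)C[C@@]23OC(=O)[C@@]2(C)C(=O)[C@H](C[C@H]23)[C@H](C)C1 | intermediate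
30 | α-silyl cyclohexanone (C23–SiMe3) | C[C@@H]1CCC[C@H]2C=C(C(=O)OCC[Si](C)(C)C)[C@@H](C)C[C@@]23OC(=O)[C@@]2(C)C(=O)C([Si](C)(C)C)[C@H](C[C@H]23)[C@H](C)C1 | intermediate (not isolated)
31 | ring-enlarged cyclohexanone (C21=O, C23H2) | C[C@@H]1CCC[C@H]2C=C(C(=O)OCC[Si](C)(C)C)[C@@H](C)C[C@@]23OC(=O)[C@@]2(C)C(=O)C[C@H](C[C@H]23)[C@H](C)C1 | intermediate
32 | 1,2-dione 2-(trimethylsilyl)ethyl ester | C[C@@H]1CCC[C@H]2C=C(C(=O)OCC[Si](C)(C)C)[C@@H](C)C[C@@]23OC(=O)[C@@]2(C)C(=O)C(=O)[C@H](C[C@H]23)[C@H](C)C1 | intermediate
33 | CNP0115928.1 | C[C@@H]1CCC[C@H]2C=C(C(=O)O)[C@@H](C)C[C@@]23OC(=O)[C@@]2(C)C(=O)C(=O)[C@H](C[C@H]23)[C@H](C)C1 | target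

Total step count: 24. Longest linear sequence: 16 steps (1–3, 6–8, 15–24; the branch 9–14, 15–24 is equally long).

Steps most likely to fail

Step 22. The diazo carbon may fail to reach the shielded C21 carbonyl, or the diazonium intermediate may collapse to the spiro-epoxide or shift C19 instead of C25. The fallback sets out from 29 and replaces the diazo homologation by an α-ketol ring enlargement. Vinylmagnesium bromide with CeCl3 (THF, −78 °C) should add to C21 to give the vinyl carbinol F1. Ozonolysis of the vinyl group (O3, CH2Cl2/MeOH, −78 °C, dye end-point to spare the electron-poor enoate, then Me2S) should give the hydroxy aldehyde F2. Under BF3·OEt2 (CH2Cl2, 0 °C) F2 should undergo the α-ketol rearrangement to the ring-enlarged ketol F3 (or its C21-hydroxy/C23-keto isomer; either 1,2-shift leads to the same dione). Oxidation with Cu(OAc)2 in AcOH/MeOH would then return to the route at 32, bypassing 31.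

Step 17. The enol silane may be over-reduced, the hindered butenolide may stall, or the C3=C4 bond may migrate and scramble C2. The fallback sets out from 24 and separates the two reductions. Conjugate reduction with [(Ph3P)CuH]6 (toluene, 25 °C) should deliver hydride to C27 from the open face and give the saturated lactone F4 with C3=C4 intact. Diimide (2-nitrobenzenesulfonyl hydrazide, Et3N, CH2Cl2) would then reduce only the disubstituted alkene and return to the route at 25.

Step 23. Hot selenium dioxide may over-oxidise (dehydrogenation of the dione, allylic oxidation of the cyclohexene). The fallback sets out from 31 and proceeds by enolate hydroxylation. KHMDS (THF, −78 °C) followed by 2-(phenylsulfonyl)-3-phenyloxaziridine should give the ketol F5 (the same C23-hydroxy ketone as F3, C23 epimers). Oxidation with Dess–Martin periodinane (CH2Cl2, 25 °C) would return to the route at 32.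

Further compounds
F1 | step 22 | vinyl carbinol at C21 | C[C@@H]1CCC[C@H]2C=C(C(=O)OCC[Si](C)(C)C)[C@@H](C)C[C@@]23OC(=O)[C@@]2(C)C(O)(C=C)[C@H](C[C@H]23)[C@H](C)C1
F2 | step 22 | α-hydroxy aldehyde at C21 | C[C@@H]1CCC[C@H]2C=C(C(=O)OCC[Si](C)(C)C)[C@@H](C)C[C@@]23OC(=O)[C@@]2(C)C(O)(C=O)[C@H](C[C@H]23)[C@H](C)C1
F3 | step 22 | ring-enlarged ketol (C21=O, C23–OH) | C[C@@H]1CCC[C@H]2C=C(C(=O)OCC[Si](C)(C)C)[C@@H](C)C[C@@]23OC(=O)[C@@]2(C)C(=O)C(O)[C@H](C[C@H]23)[C@H](C)C1
F4 | step 17 | saturated lactone with C3=C4 intact | C[C@@H]1C=CC[C@H]2C=C(O[Si](C)(C)C(C)(C)C)[C@@H](C)C[C@@]23OC(=O)C[C@H]3CC(C(=O)OC)[C@H](C)C1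
F5 | step 23 | ketol (C21=O, C23–OH) | C[C@@H]1CCC[C@H]2C=C(C(=O)OCC[Si](C)(C)C)[C@@H](C)C[C@@]23OC(=O)[C@@]2(C)C(=O)C(O)[C@H](C[C@H]23)[C@H](C)C1
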